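**Strategy.** The route rests on cutting ring N2 of the naphthalene (C1′–C4′, C4a′, C8a′) away from a 5-aryl-tetrahydroisoquinoline. Because this ring does not touch the C5–C8′ biaryl bond, it can be grown last. A base-generated C4a′–C8a′ aryne takes up a vinylketene silyl acetal in one [4+2] operation that forms C1′–C8a′ and C4′–C4a′ and delivers the C4′ naphthol, steered by the C5′ methoxy group. The precursor is the (1R,3R)-8-benzyloxy-6-methoxy-1,2,3-trimethyltetrahydroisoquinoline carrying a 3-bromo-4-methoxyphenyl group at C5. Its phenyl ring has hydrogen at both ortho positions, so it is easy to attach by Suzuki coupling.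

Key step: step 11

Assumption: the given structure fixes only C1 and C3 (both R) and not the sense of the hindered C5–C8′ axis, so the axis that arises in step 11 is not controlled and compounds 20–22 are expected as two atropo-diastereomers, separable by chromatography if one is wanted.

Step 1
Reactants: 1 2′,6′-dihydroxy-4′-methoxyacetophenone
Product: 2 1-[2-(benzyloxy)-6-hydroxy-4-methoxyphenyl]ethanone
Conditions: BnBr (1.0 equiv), K2CO3, acetone, reflux
Reagents that add atoms: benzyl bromide, BrCc1ccccc1
Why: Williamson ether synthesis in which one of the two equivalent phenols is benzylated and the second, held in a hydrogen bond to the acetyl carbonyl, should stay free, so the later C8 oxygen is protected from the start.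

Step 2
Reactants: 2 1-[2-(benzyloxy)-6-hydroxy-4-methoxyphenyl]ethanone
Product: 3 2-acetyl-3-(benzyloxy)-5-methoxyphenyl trifluoromethanesulfonate
Conditions: Tf2O, pyridine, CH2Cl2, 0 °C
Reagents that add atoms: trifluoromethanesulfonic anhydride, O=S(=O)(OS(=O)(=O)C(F)(F)F)C(F)(F)F
Why: O-sulfonylation of the remaining phenol gives an aryl triflate that the ortho acetyl group activates for oxidative addition.

Step 3
Reactants: 4 tert-butyl N-[(2R)-1-hydroxypropan-2-yl]carbamate (N-Boc-D-alaninol)
Product: 5 tert-butyl N-[(2R)-1-iodopropan-2-yl]carbamate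
Conditions: I2, PPh3, imidazole, CH2Cl2, 0 °C → rt
Reagents that add atoms: iodine, II
Why: Appel iodination of the primary alcohol under buffered conditions leaves the carbamate and the stereocentre, which is not a reacting centre, untouched.

Step 4
Reactants: 5 tert-butyl N-[(2R)-1-iodopropan-2-yl]carbamate, 3 2-acetyl-3-(benzyloxy)-5-methoxyphenyl trifluoromethanesulfonate
Product: 7 tert-butyl N-[(2R)-1-[2-acetyl-3-(benzyloxy)-5-methoxyphenyl]propan-2-yl]carbamate, via alkylzinc iodide 6 (not isolated)
Conditions: Zn dust (I2-activated), DMF, rt; then 3, Pd2(dba)3, SPhos (2-dicyclohexylphosphino-2′,6′-dimethoxybiphenyl), DMF, 45 °C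
Reagents that add atoms: none
Why: Negishi coupling in which zinc inserts into the primary C–I bond, the β-carbamate zinc reagent is stable enough in DMF, and the zerovalent palladium catalyst formed from Pd2(dba)3 and SPhos should join it to the triflate carbon without touching the ketone or the stereocentre one carbon away from the metal.

Step 5
Reactants: 7 tert-butyl N-[(2R)-1-[2-acetyl-3-(benzyloxy)-5-methoxyphenyl]propan-2-yl]carbamate
Product: 9 (3R)-8-(benzyloxy)-6-methoxy-1,3-dimethyl-3,4-dihydroisoquinoline, via amino ketone 8 (not isolated)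
Conditions: HCl (4 M in dioxane), CH2Cl2, rt; then aq. NaHCO3, CH2Cl2, rt
Reagents that add atoms: none
Why: Acidolysis of the Boc group frees the primary amine, which after neutralisation should condense with the ortho ketone to the conjugated six-membered cyclic imine (intramolecular imine formation), C3 being unaffected.

Step 6
Reactants: 9 (3R)-8-(benzyloxy)-6-methoxy-1,3-dimethyl-3,4-dihydroisoquinoline
Product: 11 (1R,3R)-8-(benzyloxy)-6-methoxy-1,2,3-trimethyl-1,2,3,4-tetrahydroisoquinoline, via N-methyliminium iodide 10 (not isolated)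
Conditions: MeI, acetone, 40 °C; evaporate; NaBH4, MeOH, −78 → 0 °C
Reagents that add atoms: iodomethane, CI
Why: N-alkylation followed by iminium reduction, in which the C3 methyl group of the iminium ion turns pseudo-axial to avoid the adjacent N-methyl group and borohydride adds to C1 along the axial path on that same face through a half-chair transition state, so that H-1 ends cis to the C3 methyl group and the two C-methyl groups trans (1R).

Step 7
Reactants: 11 (1R,3R)-8-(benzyloxy)-6-methoxy-1,2,3-trimethyl-1,2,3,4-tetrahydroisoquinoline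
Product: 12 (1R,3R)-8-(benzyloxy)-5-iodo-6-methoxy-1,2,3-trimethyl-1,2,3,4-tetrahydroisoquinoline
Conditions: N-iodosuccinimide (1.0 equiv), CF3CO2H (2 equiv), MeCN, 0 °C → rt; aq. NaHCO3/Na2S2O3
Reagents that add atoms: N-iodosuccinimide, O=C1CCC(=O)N1I
Why: Electrophilic aromatic iodination with the amine protonated should go to C5 (para to benzyloxy, ortho to methoxy) and not to C7, which is crowded between two alkoxy groups.

Step 8
Reactants: 12 (1R,3R)-8-(benzyloxy)-5-iodo-6-methoxy-1,2,3-trimethyl-1,2,3,4-tetrahydroisoquinoline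
Product: 13 (1R,3R)-8-(benzyloxy)-6-methoxy-1,2,3-trimethyl-5-(4,4,5,5-tetramethyl-1,3,2-dioxaborolan-2-yl)-1,2,3,4-tetrahydroisoquinoline
Conditions: pinacolborane, Et3N, PdCl2(MeCN)2, SPhos, 1,4-dioxane, 80 °C
Reagents that add atoms: pinacolborane, CC1(C)OBOC1(C)C
Why: Miyaura-type borylation of the aryl iodide with PdCl2(MeCN)2 and a bulky biarylphosphine that tolerates two ortho substituents, under conditions inert to the amine, the benzyl ether and both stereocentres.

Step 9
Reactants: 13 (1R,3R)-8-(benzyloxy)-6-methoxy-1,2,3-trimethyl-5-(4,4,5,5-tetramethyl-1,3,2-dioxaborolan-2-yl)-1,2,3,4-tetrahydroisoquinoline, 14 2-bromo-4-iodoanisole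
Product: 15 (1R,3R)-8-(benzyloxy)-5-(3-bromo-4-methoxyphenyl)-6-methoxy-1,2,3-trimethyl-1,2,3,4-tetrahydroisoquinoline
Conditions: 14 (2 equiv), Pd(PPh3)4, Ba(OH)2, DME/H2O, 80 °C
Reagents that add atoms: none
Why: Suzuki–Miyaura coupling in which Pd(PPh3)4 should insert into the C–I bond of 14 far faster than into its C–Br bond, so the bromine survives as the later aryne handle and the new biaryl has no ortho substituent on the phenyl side.

Step 10
Reactants: 16 methyl 3-methylbut-2-enoate
Product: 17 (1Z)-1-methoxy-3-methyl-1-(trimethylsilyloxy)buta-1,3-diene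
Conditions: LiN(iPr)2, THF, −78 °C; Me3SiCl, −78 °C → rt; distil
Reagents that add atoms: chlorotrimethylsilane, C[Si](C)(C)Cl
Why: γ-Deprotonation of the enoate gives the extended enolate, which is silylated on oxygen to the vinylketene silyl acetal (silyl ketene acetal formation).

Step 11
Reactants: 15 (1R,3R)-8-(benzyloxy)-5-(3-bromo-4-methoxyphenyl)-6-methoxy-1,2,3-trimethyl-1,2,3,4-tetrahydroisoquinoline, 17 (1Z)-1-methoxy-3-methyl-1-(trimethylsilyloxy)buta-1,3-diene
Product: 20 5-[(1R,3R)-8-(benzyloxy)-6-methoxy-1,2,3-trimethyl-1,2,3,4-tetrahydroisoquinolin-5-yl]-8-methoxy-3-methylnaphthalen-1-ol, via aryne 18 (not isolated), via ketal cycloadduct 19 (not isolated)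
Conditions: 17 (3 equiv), lithium 2,2,6,6-tetramethylpiperidide (3 equiv, from n-BuLi and 2,2,6,6-tetramethylpiperidine), THF, −78 °C → rt; then 1 M HCl, rt; NaHCO3
Reagents that add atoms: none
Why: The amide base removes the only hydrogen ortho to bromine (on C8a′; the other ortho carbon carries methoxy), and loss of LiBr gives aryne 18, whose strained bond lies between the C5′ methoxy carbon and the C8′ aryl carbon. The electron-rich diene 17 then adds in an asynchronous, polarity-matched aryne Diels–Alder reaction, the closest known type being the [4+2] addition of vinylketene silyl acetals to methoxy-substituted benzynes that gives 1-naphthols. Ring N2 is closed by this intermolecular [4+2] annulation, both new bonds (C1′–C8a′ and C4′–C4a′) forming across the one aryne bond, and the mixed ketal 19 loses methanol and its silyl group during the acidic work-up so that the ring aromatises as the C4′ naphthol. No stereocentre is formed; the C5–C8′ axis becomes hindered here and is not controlled. The selectivity that matters is the orientation of the diene: the inductive pull of the C5′ methoxy group makes C8a′ the electrophilic aryne carbon, so the nucleophilic CH2 terminus should bond there and the acetal carbon at C4a′, and because CH2 is the small end of the diene the neighbouring aryl group at C8′ does not oppose this.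

Step 12
Reactants: 20 5-[(1R,3R)-8-(benzyloxy)-6-methoxy-1,2,3-trimethyl-1,2,3,4-tetrahydroisoquinolin-5-yl]-8-methoxy-3-methylnaphthalen-1-ol
Product: 21 (1R,3R)-8-(benzyloxy)-5-(4,5-dimethoxy-7-methylnaphthalen-1-yl)-6-methoxy-1,2,3-trimethyl-1,2,3,4-tetrahydroisoquinoline
Conditions: Me3SiCHN2 (2 M in hexanes), iPr2NEt, MeCN/MeOH, rt
Reagents that add atoms: (trimethylsilyl)diazomethane, C[Si](C)(C)C=[N+]=[N-]
Why: O-methylation of the naphthol by proton transfer to the diazoalkane and collapse of the resulting ion pair, chosen because this reagent, unlike an alkyl halide, cannot quaternise the tertiary amine.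

Step 13
Reactants: 21 (1R,3R)-8-(benzyloxy)-5-(4,5-dimethoxy-7-methylnaphthalen-1-yl)-6-methoxy-1,2,3-trimethyl-1,2,3,4-tetrahydroisoquinoline
Product: 22 ancistrocongoline B, (1R,3R)-5-(4,5-dimethoxy-7-methylnaphthalen-1-yl)-6-methoxy-1,2,3-trimethyl-1,2,3,4-tetrahydroisoquinolin-8-ol
Conditions: H2 (1 atm), Pd(OH)2/C, MeOH/EtOAc, rt
Reagents that add atoms: none
Why: Hydrogenolysis of the benzyl aryl ether over Pd(OH)2/C should free the C8 phenol while the methyl ethers, the naphthalene and the ring C1–N bond stay intact under these mild conditions.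

**Compound list**

1 | 2′,6′-dihydroxy-4′-methoxyacetophenone | COc1cc(O)c(C(C)=O)c(O)c1 | starting material
2 | 1-[2-(benzyloxy)-6-hydroxy-4-methoxyphenyl]ethanone | COc1cc(O)c(C(C)=O)c(OCc2ccccc2)c1 | intermediate
3 | 2-acetyl-3-(benzyloxy)-5-methoxyphenyl trifluoromethanesulfonate | COc1cc(OS(=O)(=O)C(F)(F)F)c(C(C)=O)c(OCc2ccccc2)c1 | intermediate
4 | tert-butyl N-[(2R)-1-hydroxypropan-2-yl]carbamate (N-Boc-D-alaninol) | C[C@@H](NC(=O)OC(C)(C)C)CO | starting material
5 | tert-butyl N-[(2R)-1-iodopropan-2-yl]carbamate | C[C@@H](NC(=O)OC(C)(C)C)CI | intermediate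
6 | [(2R)-2-(tert-butoxycarbonylamino)propyl]zinc iodide | C[C@@H](NC(=O)OC(C)(C)C)C[Zn]I | intermediate
7 | tert-butyl N-[(2R)-1-[2-acetyl-3-(benzyloxy)-5-methoxyphenyl]propan-2-yl]carbamate | COc1cc(C[C@@H](C)NC(=O)OC(C)(C)C)c(C(C)=O)c(OCc2ccccc2)c1 | intermediate
8 | 1-[2-[(2R)-2-aminopropyl]-6-(benzyloxy)-4-methoxyphenyl]ethanone | COc1cc(C[C@@H](C)N)c(C(C)=O)c(OCc2ccccc2)c1 | intermediate
9 | (3R)-8-(benzyloxy)-6-methoxy-1,3-dimethyl-3,4-dihydroisoquinoline | COc1cc(OCc2ccccc2)c2c(c1)C[C@@H](C)N=C2C | intermediate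
10 | (3R)-8-(benzyloxy)-6-methoxy-1,2,3-trimethyl-3,4-dihydroisoquinolin-2-ium iodide | COc1cc(OCc2ccccc2)c2c(c1)C[C@@H](C)[N+](C)=C2C.[I-] | intermediate
11 | (1R,3R)-8-(benzyloxy)-6-methoxy-1,2,3-trimethyl-1,2,3,4-tetrahydroisoquinoline | COc1cc(OCc2ccccc2)c2c(c1)C[C@@H](C)N(C)[C@@H]2C | intermediate
12 | (1R,3R)-8-(benzyloxy)-5-iodo-6-methoxy-1,2,3-trimethyl-1,2,3,4-tetrahydroisoquinoline | COc1cc(OCc2ccccc2)c2c(c1I)C[C@@H](C)N(C)[C@@H]2C | intermediate
13 | (1R,3R)-8-(benzyloxy)-6-methoxy-1,2,3-trimethyl-5-(4,4,5,5-tetramethyl-1,3,2-dioxaborolan-2-yl)-1,2,3,4-tetrahydroisoquinoline | COc1cc(OCc2ccccc2)c2c(c1B3OC(C)(C)C(C)(C)O3)C[C@@H](C)N(C)[C@@H]2C | intermediate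
14 | 2-bromo-4-iodoanisole | COc1ccc(I)cc1Br | starting material
15 | (1R,3R)-8-(benzyloxy)-5-(3-bromo-4-methoxyphenyl)-6-methoxy-1,2,3-trimethyl-1,2,3,4-tetrahydroisoquinoline | COc1cc(OCc2ccccc2)c2c(c1-c3ccc(OC)c(Br)c3)C[C@@H](C)N(C)[C@@H]2C | intermediate
16 | methyl 3-methylbut-2-enoate | COC(=O)C=C(C)C | starting material
17 | (1Z)-1-methoxy-3-methyl-1-(trimethylsilyloxy)buta-1,3-diene | CO/C(O[Si](C)(C)C)=C/C(C)=C | intermediate
18 | (1R,3R)-8-(benzyloxy)-6-methoxy-5-(4-methoxy-2,3-didehydrophenyl)-1,2,3-trimethyl-1,2,3,4-tetrahydroisoquinoline (C4a′–C8a′ aryne) | COc1cc(OCc2ccccc2)c2c(c1C3=CC=C(OC)C#C3)C[C@@H](C)N(C)[C@@H]2C | intermediate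
19 | (1R,3R)-8-(benzyloxy)-5-[4,5-dimethoxy-7-methyl-5-(trimethylsilyloxy)-5,8-dihydronaphthalen-1-yl]-6-methoxy-1,2,3-trimethyl-1,2,3,4-tetrahydroisoquinoline (cycloadduct, mixed ketal at C4′) | COc1cc(OCc2ccccc2)c2c(c1-c3ccc(OC)c4c3CC(C)=CC4(OC)O[Si](C)(C)C)C[C@@H](C)N(C)[C@@H]2C | intermediate
20 | 5-[(1R,3R)-8-(benzyloxy)-6-methoxy-1,2,3-trimethyl-1,2,3,4-tetrahydroisoquinolin-5-yl]-8-methoxy-3-methylnaphthalen-1-ol | COc1cc(OCc2ccccc2)c2c(c1-c3ccc(OC)c4c(O)cc(C)cc34)C[C@@H](C)N(C)[C@@H]2C | intermediate
21 | (1R,3R)-8-(benzyloxy)-5-(4,5-dimethoxy-7-methylnaphthalen-1-yl)-6-methoxy-1,2,3-trimethyl-1,2,3,4-tetrahydroisoquinoline | COc1cc(OCc2ccccc2)c2c(c1-c3ccc(OC)c4c(OC)cc(C)cc34)C[C@@H](C)N(C)[C@@H]2C | intermediate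
22 | ancistrocongoline B, (1R,3R)-5-(4,5-dimethoxy-7-methylnaphthalen-1-yl)-6-methoxy-1,2,3-trimethyl-1,2,3,4-tetrahydroisoquinolin-8-ol | COc1cc(O)c2c(c1-c1ccc(OC)c3c(OC)cc(C)cc13)C[C@@H](C)N(C)[C@@H]2C | target

**Count and risks**

Total step count: 13. Longest linear sequence: 11 steps (steps 1, 2, 4 to 9 and 11 to 13, from compound 1); steps 3 and 10 are one-step side branches.

Steps most likely to fail:

1. Step 11. Removal of the C8a′ hydrogen may be slow, because it sits between bromine and the twisted, doubly ortho-substituted isoquinoline ring. The amide base would then be spent on the benzylic CH2 of the ether or add to the aryne, and the diene would decay before it is trapped. The fallback enters the same aryne from the other side and sets out from boronate 13. Coupling of 13 at the C–Br bond of commercial 4-bromo-3-chloroanisole (Pd(PPh3)4, Ba(OH)2, DME/H2O, 80 °C) should give (1R,3R)-8-(benzyloxy)-5-(2-chloro-4-methoxyphenyl)-6-methoxy-1,2,3-trimethyl-1,2,3,4-tetrahydroisoquinoline F1. In F1 the hydrogen to be removed is on C4a′, between chlorine and methoxy, so it is much more acidic and unhindered. LiN(iPr)2 in THF at −78 °C should metalate it, and LiCl is lost on warming in the presence of diene 17 to give the same aryne 18 and cycloadduct 19. Acidic work-up returns to the route at naphthol 20. The price is a biaryl coupling with three ortho substituents.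

2. Step 4. The β-carbamate zinc reagent may undergo β-elimination or be protonated before the triflate has undergone oxidative addition. The fallback replaces zinc by boron and sets out from iodide 5. Borylation of 5 (B2pin2, CuI, PPh3, LiOtBu, DMF, rt) should give tert-butyl N-[(2R)-1-(4,4,5,5-tetramethyl-1,3,2-dioxaborolan-2-yl)propan-2-yl]carbamate F2. KHF2 in MeOH/H2O converts F2 into potassium [(2R)-2-(tert-butoxycarbonylamino)propyl]trifluoroborate F3, a bench-stable salt that does not eliminate. B-alkyl Suzuki–Miyaura coupling of F3 with triflate 3 (PdCl2(dppf), Cs2CO3, THF/H2O, 80 °C) returns to the route at compound 7.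

3. Step 6. Hydride may be delivered to the other face of the iminium ion, which would give the cis (1S,3R) isomer, or some over-alkylation may occur if iodomethane is not fully removed. The fallback reduces first and methylates afterwards, and sets out from imine 9. Reduction of 9 with LiAlH4 in the presence of AlMe3 (THF, −78 °C), a trans-selective protocol for 1,3-dimethyl-3,4-dihydroisoquinolines, should give (1R,3R)-8-(benzyloxy)-6-methoxy-1,3-dimethyl-1,2,3,4-tetrahydroisoquinoline F4. Reductive amination of F4 with aqueous formaldehyde and NaBH(OAc)3 in 1,2-dichloroethane returns to the route at compound 11. Should the two diastereomers form together, they can be separated at the stage of F4 before the methyl group is added.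

**Further compounds**

F1 | step 11 | (1R,3R)-8-(benzyloxy)-5-(2-chloro-4-methoxyphenyl)-6-methoxy-1,2,3-trimethyl-1,2,3,4-tetrahydroisoquinoline | COc1cc(OCc2ccccc2)c2c(c1-c3ccc(OC)cc3Cl)C[C@@H](C)N(C)[C@@H]2C
F2 | step 4 | tert-butyl N-[(2R)-1-(4,4,5,5-tetramethyl-1,3,2-dioxaborolan-2-yl)propan-2-yl]carbamate | C[C@@H](NC(=O)OC(C)(C)C)CB1OC(C)(C)C(C)(C)O1
F3 | step 4 | potassium [(2R)-2-(tert-butoxycarbonylamino)propyl]trifluoroborate | C[C@@H](NC(=O)OC(C)(C)C)C[B-](F)(F)F.[K+]
F4 | step 6 | (1R,3R)-8-(benzyloxy)-6-methoxy-1,3-dimethyl-1,2,3,4-tetrahydroisoquinoline | COc1cc(OCc2ccccc2)c2c(c1)C[C@@H](C)N[C@@H]2C
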